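**Assumption:** (−)-levoglucosenone (made from cellulose and sold in bulk) and (2E,6E)-farnesyl bromide are catalogue items. Sugar C5 of natural levoglucosenone already has the configuration of the carbinol carbon in the drawn enantiomer.

## Retrosynthetic overview
1. The target comes from the epoxy-cyclohexane-1,3-dione by regioselective O-methylation at the carbonyl remote from the quaternary carbon.
2. The carbocycle is formed last, by intramolecular Claisen transfer of a lactone acyl group onto the CH3 of a 5-acetyl-α,β-epoxy-γ-butyrolactone. This step also releases the free C–OH.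
3. The acetyl group comes from C1 homologation of an aldehyde. The γ-lactone comes from Baeyer–Villiger excision of the anomeric carbon of an epoxy-levoglucosenone.
4. The oxirane comes from exo-face nucleophilic epoxidation of the bicyclic enone. The ring–farnesyl bond comes from a visible-light Ni/photoredox coupling of 3-iodolevoglucosenone with farnesyl bromide.
5. Ring order: bicyclic acetal (bought), then oxirane, then γ-lactone, then cyclohexenone.

"Farnesyl" below means (2E,6E)-3,7,11-trimethyldodeca-2,6,10-trien-1-yl.

## Route

**Step 1**
Reactants: 1, (−)-levoglucosenone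
Product: 2, 3-iodolevoglucosenone
Conditions: I2, pyridine, CH2Cl2, 0 °C to rt, dark
Reagents that add atoms: iodine, II
Why: Johnson α-iodination (pyridine conjugate addition, enolate iodination, E1cB loss of pyridine) is established on this enone and touches no stereocenter.

**Step 2**
Reactants: 2, 3-iodolevoglucosenone; 3, (2E,6E)-farnesyl bromide
Product: 4, 3-farnesyl-levoglucosenone
Conditions: NiBr2·glyme (10 mol %), dtbbpy (12 mol %), 4CzIPN (2 mol %), Hantzsch ester (1.5 equiv), Na2CO3, DMA, 450 nm LEDs, 20 °C, with 3 (1.5 equiv) added by syringe pump
Reagents that add atoms: farnesyl bromide, BrC/C=C(\C)CC/C=C(\C)CCC=C(C)C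
Why: Proposed new method: light-driven reductive vinyl–allyl cross-electrophile coupling of an α-iodoenone with a polyprenyl bromide, in which Ni(0) inserts into the C(sp2)–I bond, 4CzIPN•− (about −1.2 V, turned over by Hantzsch ester) reduces vinyl-Ni(II) to vinyl-Ni(I), this takes up farnesyl bromide to give vinyl(η3-farnesyl)Ni(III), and fast reductive elimination at the unsubstituted allyl terminus gives the linear skipped diene with the E geometry retained (the alkyl alkenes and the enone lie above the sensitiser's triplet energy); the closest known reactions are Zn/Mn-driven Ni-catalysed reductive couplings of vinyl halides with allylic electrophiles and metallaphotoredox aryl-halide/alkyl-halide couplings; no stereocenter is formed.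

**Step 3**
Reactants: 4, 3-farnesyl-levoglucosenone
Product: 5, exo-3,4-epoxide of 4
Conditions: t-BuOOH (decane), Triton B (cat.), THF, 0 °C
Reagents that add atoms: tert-butyl hydroperoxide, CC(C)(C)OO
Why: In this Weitz–Scheffer epoxidation t-BuOO− attacks C4 only from the face opposite the 1,6-anhydro bridge (as all conjugate additions to levoglucosenone do) and the enolate closes on O–O, so both oxirane stereocenters are set by the purchased bicycle, while the electron-rich farnesyl alkenes ignore a nucleophilic oxidant.

**Step 4**
Reactants: 5, epoxy ketone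
Product: 6, epoxy-γ-lactone alcohol
Conditions: 30% aq H2O2 (1.2 equiv), Na2HPO4, t-BuOH/H2O, 0 to 25 °C; Na2S2O3 quench; then KHCO3, MeOH, 0 °C
Reagents that add atoms: hydrogen peroxide, OO (oxygen inserted next to C2; the anomeric carbon leaves as formate)
Why: In this Baeyer–Villiger oxidation the doubly oxygen-stabilised anomeric carbon migrates in preference to the oxiranyl carbon (plain H2O2 converts levoglucosenone and Cyrene to their lactones in the same way), the acyloxy-orthoformate collapses to the γ-lactone 6-O-formate that mild methanolysis removes, and buffered stoichiometric H2O2 neither epoxidises trisubstituted alkenes nor touches a stereocenter.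

**Step 5**
Reactants: 6, epoxy-lactone alcohol
Product: 7, epoxy-lactone aldehyde (used crude)
Conditions: Dess–Martin periodinane, NaHCO3, CH2Cl2, 0 °C
Reagents that add atoms: none
Why: Dess–Martin oxidation is neutral and fast, so the alkenes, oxirane and lactone survive and the α-acyloxy stereocenter does not epimerise.

**Step 6**
Reactants: 7, aldehyde
Product: 8, 5-acetyl epoxy-lactone
Conditions: TMSCHN2 (1.3 equiv), Sc(OTf)3 (5 mol %), CH2Cl2, −78 to −20 °C; aq citric acid/silica work-up
Reagents that add atoms: trimethylsilyldiazomethane, C[Si](C)(C)C=[N+]=[N-] (delivers CH2)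
Why: This is a formal formyl C–H insertion (Büchner–Curtius–Schlotterbeck-type homologation) in which the diazo carbon adds to the aldehyde, a 1,2-hydride shift expels N2 and the α-silyl ketone is protodesilylated on work-up, all without base so the adjacent stereocenter is kept.

**Step 7**
Reactants: 8, acetyl lactone
Product: 9, epoxy-4-hydroxy-cyclohexane-1,3-dione (enolised)
Conditions: LiHMDS (2.1 equiv), THF, −78 to −20 °C (8 added to the base); pH 5 buffer
Reagents that add atoms: none
Why: In this intramolecular crossed Claisen condensation the kinetic CH3 enolate attacks the lactone carbonyl held cis across the oxirane, through an exo-epoxy-7-oxanorbornane-type tetrahedral intermediate that collapses to the stabilised 1,3-dione enolate and frees the carbinol oxygen with its configuration unchanged (Payne migration is blocked because OH and oxirane are cis).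

**Step 8**
Reactants: 9, epoxy dione
Product: 10, yanuthone X2
Conditions: MeOH, HC(OMe)3, PPTS (10 mol %), 23 °C
Reagents that add atoms: methanol, CO (trimethyl orthoformate, COC(OC)OC, serves as water scavenger and methoxy source)
Why: Acid-catalysed vinylogous esterification under thermodynamic control places the methoxy group on the carbonyl remote from the quaternary carbon (4,4-disubstituted cyclohexane-1,3-diones likewise give 3-alkoxy-6,6-disubstituted enones), and the α-keto oxirane and the alcohol tolerate PPTS.

## Compound list
1 | (−)-levoglucosenone, (1S,5R)-6,8-dioxabicyclo[3.2.1]oct-2-en-4-one | C1[C@@H]2C=CC(=O)[C@H](O1)O2 | starting material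
2 | (1S,5R)-3-iodo-6,8-dioxabicyclo[3.2.1]oct-2-en-4-one | C1[C@@H]2C=C(I)C(=O)[C@H](O1)O2 | intermediate
3 | (2E,6E)-farnesyl bromide | BrC/C=C(\C)CC/C=C(\C)CCC=C(C)C | starting material
4 | (1S,5R)-3-farnesyl-6,8-dioxabicyclo[3.2.1]oct-2-en-4-one | C1[C@@H]2C=C(C/C=C(\C)CC/C=C(\C)CCC=C(C)C)C(=O)[C@H](O1)O2 | intermediate
5 | 1,6:3,4-dianhydro-3-C-farnesyl-β-D-ribo-hexopyranos-2-ulose (oxirane O anti to the C6–O6 bridge; sugar numbering 1R,3R,4R,5R) | C1[C@@H]2[C@H]3O[C@@]3(C/C=C(\C)CC/C=C(\C)CCC=C(C)C)C(=O)[C@H](O1)O2 | intermediate
6 | (1R,4R,5R)-1-farnesyl-4-(hydroxymethyl)-3,6-dioxabicyclo[3.1.0]hexan-2-one (CH2OH trans to oxirane O) | OC[C@H]1OC(=O)[C@]2(C/C=C(\C)CC/C=C(\C)CCC=C(C)C)O[C@H]12 | intermediate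
7 | (1R,4S,5R)-1-farnesyl-2-oxo-3,6-dioxabicyclo[3.1.0]hexane-4-carbaldehyde | O=C[C@H]1OC(=O)[C@]2(C/C=C(\C)CC/C=C(\C)CCC=C(C)C)O[C@H]12 | intermediate
8 | (1R,4S,5R)-4-acetyl-1-farnesyl-3,6-dioxabicyclo[3.1.0]hexan-2-one | CC(=O)[C@H]1OC(=O)[C@]2(C/C=C(\C)CC/C=C(\C)CCC=C(C)C)O[C@H]12 | intermediate
9 | (1R,5S,6R)-1-farnesyl-5-hydroxy-7-oxabicyclo[4.1.0]heptane-2,4-dione (OH cis to oxirane; exists as enol) | O=C1CC(=O)[C@]2(C/C=C(\C)CC/C=C(\C)CCC=C(C)C)O[C@@H]2[C@@H]1O | intermediate
10 | yanuthone X2, (1R,5S,6R)-1-farnesyl-5-hydroxy-4-methoxy-7-oxabicyclo[4.1.0]hept-3-en-2-one | COC1=CC(=O)[C@]2(C/C=C(\C)CC/C=C(\C)CCC=C(C)C)O[C@@H]2[C@@H]1O | target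

## Totals
Total steps: 8. Longest linear sequence: 8 (from 1). No protecting groups are used.

## Steps most likely to fail
1. **Step 2 (proposed new coupling).**
   - Risks: hydrodeiodination of 2, farnesyl homodimer, and E/Z or branched leakage through a long-lived π-allyl-nickel species.
   - Fallback (known chemistry, different disconnection): drop the cross-coupling. Alkylate methyl bis(2,2,2-trifluoroethyl)phosphonoacetate with 3. Carry out a Still–Gennari Z-olefination with (R)-glyceraldehyde acetonide. Use aqueous acid to deprotect and lactonise to (S)-3-farnesyl-5-(hydroxymethyl)butenolide. Epoxidise with t-BuOOH/base anti to CH2OH, which rejoins the route at 6.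
2. **Step 7 (lactone-to-carbocycle Claisen).**
   - Risks: the bridged tetrahedral intermediate may be too strained, or enolisation toward the C–H next to the oxirane may open the epoxide.
   - Fallback: reverse the polarity of the closure. Add MeLi to the lactone carbonyl of a silylated derivative of 6, giving a methyl ketone on the oxirane side. Oxidise the CH2OH to the methyl ester. Close by an ordinary unbridged 6-exo Dieckmann-type Claisen of that methyl ketone enolate onto the ester, then desilylate to 9.
3. **Step 8 (regioselective enol ether).**
   - Risks: formation of the isomeric vinylogous ester, or acid-induced loss of the epoxy dione.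
   - Fallback: oxidise 9 (DMP) to the 2-hydroxy-epoxyquinone. Methylate its single acidic OH (TMSCHN2). Reduce the more electrophilic, non-vinylogous carbonyl from the face anti to the oxirane (NaBH4/CeCl3, −78 °C). This regenerates the cis-epoxy alcohol of 10.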